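The single-handed catalyst consumes both mirror-image substrates, each with the partner, so every flask carries two logarithms growing side by side.

| flask | left-handed substrate | right-handed substrate | partner | catalyst | remark | time |
|---|---|---|---|---|---|---|
| winter | 0.093 M | 0.093 M | 0.124 M | 1.2 mM | run made earlier |  |
| grey | 0.062 M | 0.062 M | 0.400 M | 2.5 mM |  | 2.0 h |
| green | 0.062 M | 0.062 M | 0.124 M | 1.2 mM |  | 2.0 h |
| ochre | 0.062 M | 0.062 M | 0.200 M | 5.0 mM |  | 2.0 h |
| teal | 0.062 M | 0.062 M | 0.200 M | 4.0 mM |  | 2.0 h |
winter run (percent of the left-handed substrate and right-handed substrate together charged)

| time / min | left-handed product / % | right-handed product / % |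
|---|---|---|
| 3.00 | 1.0 | 0.2 |
| 6.00 | 2.8 | 0.4 |
| 10.0 | 4.2 | 0.4 |
| 15.0 | 6.0 | 1.5 |
| 20.0 | 7.5 | 1.9 |
| 25.0 | 9.4 | 2.6 |

(scatter of a reading: 0.5 percentage points)
- catalyst is single-handed; left-handed substrate and right-handed substrate are mirror images of each other, charged as a racemate, each of them at the stated concentration
- steps thought possible: partner + catalyst + left-handed substrate -> catalyst + left-handed product; partner + catalyst + right-handed substrate -> catalyst + right-handed product; partner -> decomposed reagent
- no earlier run changes the charge of catalyst; that part of a forecast is a guess
1. the flasks put in order of excess of left-handed product over right-handed product, best first, at 2.0 h (grey / green / ochre / teal)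
2. the excess of left-handed product over right-handed product of the flask you put first, at 2.0 h
3. the excess of left-handed product over right-handed product of the flask you put last, at 2.0 h

We take excess as (left − right)/(left + right) of the products.

1. The rule. Taking each step as first order in catalyst, partner and substrate, the log loss of a substrate, ln(charge/remaining), grows in proportion to catalyst × the time-integral of partner, which becomes catalyst × partner × time only while partner holds steady. The ratio of the two log losses, the selectivity factor, therefore holds however the partner moves. At 25.0 min the winter run reads 9.4 % and 2.6 % of both substrates together, so we double them to reach each substrate's own charge. That gives a left-handed log loss of 0.208 and a factor of 3.90. It is a rough reading, since the right-handed value carries a scatter of 0.5 percentage points.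

2. First instants. The left-handed step leads, so in our reckoning every flask's product starts at an excess of (factor − one)/(factor + one), 59.2 %.

3. Middle. Reckoned against green, catalyst × partner is 5.38 times as large in teal and 6.72 times in ochre and in grey alike. With partner held at its charge, the left-handed log loss at 2.0 h is 1.00 in green and 6.72 in grey, which is 2.92 powers of ten.

4. End. As left-handed substrate thins, right-handed product catches up. Our excess is 47.3 % for green and 9.75 % for grey. Ochre's partner charge is smaller than grey's against equal substrate, so its partner sags sooner in proportion. We therefore order green, teal, ochre, grey.

The forecast gave green > teal > ochre > grey, with top 50 % (43 % to 57 %) and low 15 % (9 % to 23 %), on the ground “The least-converted flask therefore wins.”, and both its values stand above ours.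

The flasks give green > teal > ochre > grey: green 69.5 %, teal 49.1 %, ochre 44.5 %, grey 38.3 %.

    partner + catalyst + left-handed substrate → catalyst + left-handed product (k = 3900 M⁻² h⁻¹)
    partner + catalyst + right-handed substrate → catalyst + right-handed product (k = 550 M⁻² h⁻¹)
    partner → decomposed reagent (k = 0.480 h⁻¹)

Green's remainders at 2.00 h, 55 % left-handed and 92 % right-handed, give a factor of 7.09, above winter's 3.90. We carry green's factor to grey's neighbour, which has 6.3 × 10⁻⁴ M of catalyst and keeps 32 % of its left-handed substrate. The factor puts its right-handed remainder at 85.1 % and its excess at 64.1 %. That neighbour flask gives 64.1 %, from 34.1 % left-handed and 7.45 % right-handed product.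

Readings and results are simulated for an exercise.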